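## The problem

CNP0115465.0 is a 2-arylbenzofuran. Ring A (C-3a to C-7a) is a phloroglucinol whose three oxygens are O-1 of the furan and the hydroxyls at C-4 and C-6. Ring B is a resorcinol joined through C-1' to C-2 of the furan.

The molecule has no stereocentre and no stereogenic double bond, and ring B is symmetric about the C-2–C-1' axis, so there is no axial chirality either. Nothing has to be controlled stereochemically; every selectivity question is regiochemical.

Two of these questions are hard. C-7 carries the quaternary carbon of a 1,1-dimethylallyl group and lies between the oxygenated carbons C-6 and C-7a; tert-prenylation or a Claisen rearrangement on a preformed phloroglucinol reaches this position only in competition with C-5. C-1' is flanked by prenyl groups at C-2' and C-6', so ring B must be joined to the furan at a doubly ortho-substituted carbon.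

All three side chains are alkenes ortho to a phenol. Acid closes them to chromans or dihydrofurans, and the tetraphenol is easily oxidised, so the end game must avoid Brønsted and Lewis acids, oxidants and hydrogenation.

The feature that opens the route is the pattern of ring A: the carbon-substituted C-7 sits between two oxygen-bearing carbons, while C-5 is CH and C-3a is the ring-fusion carbon. This is the pattern produced when a vinylketene and an ynol ether are stitched into a benzene ring, with the alkyne substituent ending between the two oxygens.

## Retrosynthesis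

**20 to 19.** The last cut is four O–Si bonds: target 20 is taken back to its tetrakis(triisopropylsilyl) ether 19. Methyl or methoxymethyl ethers would need hot thiolate or acid at the end, whereas silyl ethers leave with buffered fluoride, the one reagent class that none of the alkenes or phenols objects to. The forward step must only cleave aryl silyl ethers, two of them next to bulky neighbours.

**19 to 12 and 17.** The furan is opened at C-3a–C-3 and O-1–C-2, giving iodophenol 12 (ring A complete) and arylacetylene 17 (ring B complete). Cutting the C-2–C-1' bond instead would demand an aryl–aryl coupling at the carbon between two prenyl groups. Cutting C-2=C-3 would put an ester carbonyl at that same hindered carbon. The alkyne moves the C–C bond formation to a terminal sp carbon one atom away from the prenyl groups. The forward reaction is a Sonogashira coupling followed by 5-endo-dig addition of the phenol to the alkyne through alkynylphenol 18.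

**12 to 11.** One C–I bond is cut, back to phenol 11. The forward step must iodinate ortho to the free hydroxyl. That is the only free ortho position, and the alternative para position lies between two triisopropylsilyloxy groups.

**11 to 4 and 6 (key disconnection).** Ring A is cut at C-7–C-7a and C-5–C-6 into siloxyalkyne 4 and 3-(triisopropylsilyloxy)cyclobutenone 6.

- Alkyne 4 supplies C-7 with the complete 1,1-dimethylallyl group and C-6 with its oxygen.
- Cyclobutenone 6 supplies C-7a with its oxygen, C-5, C-4 with its oxygen, and C-3a.

Against functionalising a phloroglucinol, this cut places the quaternary carbon between two oxygens by construction. It also leaves exactly one hydroxyl free, the one that becomes O-1. The enol oxygen of the four-membered ring is silylated, not alkylated, for two reasons: an alkyl ether at C-4 would need hot thiolate or a Lewis acid for its removal, and with the same silyl group on both flanking oxygens any 1,5 shift of silicon during the cascade is degenerate. Both precursors are one step from commercial materials. The forward reaction must open the cyclobutenone thermally and unite the ketene with a hindered ynol ether in one orientation.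

**4 to 1, and 6 to 5.** In 4 the C≡C–O unit is cut back to the ester carbonyl of ethyl 2,2-dimethylbut-3-enoate 1; a one-carbon homologation through an ynolate supplies the second alkyne carbon. In 6 the O–Si bond is cut back to cyclobutane-1,3-dione 5. Both forward steps are enolate or ynolate O-silylations.

**17 to 16, 15, 14 and 13.** The alkyne carbon of 17 is removed to give aldehyde 16. The two aryl–prenyl bonds are cut to dibromide 15, the two C–Br bonds to bis-silyl ether 14, and the silyl groups to commercial 3,5-dihydroxybenzaldehyde 13. The aldehyde is preferred to the corresponding ester as the C-1' handle because it is one step from the alkyne and activates both bromides for oxidative addition. The forward sequence needs a 2,6-selective dibromination (C-4 is shielded by two silyl ethers) and a double prenyl cross-coupling that keeps the linear prenyl group.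

## Roads not taken

**Alternative 1:** The cut is the C-2=C-3 double bond. The phenol oxygen of ring A is acylated by the ring B acid, and the benzylic carbon that becomes C-3 carries a triphenylphosphonium group, as in salt A2. Base generates the ylide, which attacks its own ester carbonyl and closes the furan to the tetrakis(methoxymethyl) ether A1.

- Merits: convergent, metal-free, the furan can close only one way, and ring B enters at the carboxylic acid level without one-carbon homologation.
- Weak points: in A2 the ester joins an oxygen flanked by the C-7 quaternary carbon to a carbonyl flanked by two prenyl groups, so both the acylation and the oxaphosphetane formation occur at a mesitoate-like centre. The phosphonium group is normally installed with PPh3·HBr on a 2-hydroxybenzyl alcohol, which means hot acid next to the 1,1-dimethylallyl group. A1 must lose four methoxymethyl groups under acid with three acid-sensitive alkenes present. The plan also does not say how C-7 is told from C-5 when the ring A half is made.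
- Comparison: this is a furan-closing tactic, so it competes with steps 4 and 9, not with step 3. It is better in needing no regioselective iodination and no palladium. The chosen plan sets against this a C–C bond formed at a terminal alkyne carbon remote from the prenyl groups, a fluoride-only end game, and a ring A whose substitution is fixed by ring construction.

**Alternative 2:** The cut is C-3'–C-4' of ring B, taken back to a saturated precursor. Alkoxide converts the methyl ketone of δ-keto ester A4 into its enolate, which attacks the ester carbon to give cyclohexane-1,3-dione A3. A dehydrogenation must then turn A3 into the resorcinol.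

- Merits: the two prenyl groups sit on sp3 carbons α to carbonyl groups, where ordinary enolate alkylation places them with no aromatic regiochemistry to control. The C-2–C-1' bond is made at an sp3 carbon by conjugate addition, not at a di-ortho-substituted arene. In both respects it is better than steps 6, 7 and 9 of the chosen plan, which rely on a selective dibromination and a double cross-coupling.
- Weak points: A3 is one oxidation level below ring B. The usual dehydrogenating agents (iodine, DDQ, Hg(OAc)2, palladium on carbon at high temperature) also attack prenyl groups, the vinyl group and the electron-rich benzofuran. A4 and A3 carry three stereocentres that are made only to be destroyed and must be handled as diastereomer mixtures. The methine positions of A4 compete with the methyl group for enolisation. Ring A, with its C-7 problem, still has to be supplied.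
- Comparison: the chosen plan sets against the easier prenyl placement a ring B that is aromatic from the first step and four steps long, and no redox step on the assembled skeleton.

**Alternative 3:** The cut is C-4–C-5 of ring A, with the furan and ring B already in place. Base forms the enolate of the methyl ketone in furan A6 at the carbon that becomes C-5. It attacks the furan-3-carboxylate carbon (C-4), and the fused cyclohexane-1,3-dione tautomerises to the 4,6-dihydroxybenzofuran A5.

- Merits: as in the chosen plan, ring A is made last from an open chain and the 1,1-dimethylallyl group is placed by construction. Aromatisation is a tautomerisation, so no oxidant is needed. Ring A emerges with both hydroxyls free, so A5 carries two protecting groups fewer than 19; in this respect the alternative is better.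
- Weak points: the difficulty moves into A6. Its C-7 is a methine bonded to the furan, the acetyl group and the quaternary allylic carbon. Making that bond means tert-prenylation of a stabilised enolate, which prefers the linear prenyl product, or a sigmatropic detour. That methine is also the most acidic position of A6, so the condensation must pass through the less stable methyl enolate, under conditions that invite retro-Claisen cleavage. A6 is a 2,3,5-trisubstituted furan needing its own multistep synthesis with ring B attached early. A5 still needs acidic removal of two methoxymethyl groups beside three sensitive alkenes.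
- Comparison: the chosen plan brings the quaternary carbon in on an alkyne made in one step from a commercial ester, forms ring A convergently with no by-product, and needs no acid at the end. It pays with two extra silyl groups and a thermal cascade at the edge of its known scope.

Key step: step 3

Assumption: cyclobutane-1,3-dione (5), which reacts as its enol, is treated as a purchasable compound.

## Route

Step 1
Reactants: 1 ethyl 2,2-dimethylbut-3-enoate
Product: 4 [(3,3-dimethylpent-4-en-1-yn-1-yl)oxy]triisopropylsilane, via dibromo enolate 2 (not isolated), via lithium ynolate 3 (not isolated)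
Conditions: CH2Br2, lithium 2,2,6,6-tetramethylpiperidide, THF, −78 °C; LiN(SiMe3)2, −78 °C; n-BuLi, −78 °C to rt; i-Pr3SiOTf, −78 to 0 °C
Reagents that add atoms: dibromomethane, BrCBr; triisopropylsilyl trifluoromethanesulfonate, CC(C)[Si](C(C)C)(C(C)C)OS(=O)(=O)C(F)(F)F
Why: Kowalski ester homologation stopped at the ynolate: LiCHBr2 adds to the ester, LiN(SiMe3)2 converts the adduct into dibromo enolate 2, and bromine–lithium exchange triggers 1,2-migration of the tertiary alkyl group to give ynolate 3. The hard silyl triflate should trap 3 on oxygen, and the bulky silyl group makes the ynol ether isolable.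

Step 2
Reactants: 5 cyclobutane-1,3-dione
Product: 6 3-(triisopropylsilyloxy)cyclobut-2-en-1-one
Conditions: i-Pr3SiOTf, Et3N, CH2Cl2, −78 to 0 °C
Reagents that add atoms: triisopropylsilyl trifluoromethanesulfonate, CC(C)[Si](C(C)C)(C(C)C)OS(=O)(=O)C(F)(F)F
Why: Enol silylation of a 1,3-diketone: the dione is a vinylogous acid and its triethylammonium enolate should be silylated on oxygen to give the vinylogous silyl ester. The triisopropylsilyl group is chosen because it resists adventitious hydrolysis and later leaves with fluoride.

Step 3
Reactants: 6 3-(triisopropylsilyloxy)cyclobut-2-en-1-one; 4 [(3,3-dimethylpent-4-en-1-yn-1-yl)oxy]triisopropylsilane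
Product: 11 2-(2-methylbut-3-en-2-yl)-3,5-bis(triisopropylsilyloxy)phenol, via vinylketene 7 (not isolated), via vinylcyclobutenone 8 (not isolated), via dienylketene 9 (not isolated), via cyclohexadienone 10 (not isolated)
Conditions: toluene, 80 to 110 °C, sealed tube, argon
Reagents that add atoms: none
Why: Heating opens cyclobutenone 6 by 4π electrocyclic cleavage of its C(=O)–CH2 bond to vinylketene 7, which stays in equilibrium with 6. The ynol ether is polarised so that the carbon bearing the tertiary alkyl group is nucleophilic; it bonds to the ketene carbonyl carbon (future C-7–C-7a) while the oxygen-bearing alkyne carbon bonds to the ketene α-carbon (future C-6–C-5), a [2+2] cycloaddition that gives vinylcyclobutenone 8. A second 4π opening gives dienylketene 9, and ring A closes by thermal disrotatory 6π electrocyclisation between the ketene carbon and the terminal methylene, which become C-7a and C-3a; enolisation of cyclohexadienone 10 gives phenol 11. The closest known reaction type is the Danheiser benzannulation of cyclobutenones with siloxyalkynes, which gives resorcinol monosilyl ethers with the alkyne substituent between the two oxygens; a 3-silyloxy donor on the cyclobutenone and a tertiary alkyl group on the ynol ether stretch that scope. No stereocentre is formed, since the one in 8 is transient and is erased on ring opening. The selectivity needed is the orientation of the ketene–alkyne union, and the donor oxygen on the alkyne secures it, so the quaternary carbon should arrive at C-7 and the only free hydroxyl should be the one that becomes O-1. Because both flanking oxygens carry the same silyl group, a 1,5 shift of silicon between oxygens in 10 would lead to the same phenol.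

Step 4
Reactants: 11 2-(2-methylbut-3-en-2-yl)-3,5-bis(triisopropylsilyloxy)phenol
Product: 12 2-iodo-6-(2-methylbut-3-en-2-yl)-3,5-bis(triisopropylsilyloxy)phenol
Conditions: NIS (1.0 equiv), CH2Cl2, −40 to 0 °C, dark
Reagents that add atoms: N-iodosuccinimide, O=C1CCC(=O)N1I
Why: Electrophilic aromatic iodination of a phloroglucinol-type ring: the position para to the hydroxyl lies between two triisopropylsilyloxy groups and is shielded, so substitution should occur at the only free ortho carbon (future C-3a). The ring is far more nucleophilic than the monosubstituted alkene, which argues against iodoetherification at low temperature.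

Step 5
Reactants: 13 3,5-dihydroxybenzaldehyde
Product: 14 3,5-bis(triisopropylsilyloxy)benzaldehyde
Conditions: i-Pr3SiCl, imidazole, DMF, rt
Reagents that add atoms: chlorotriisopropylsilane, CC(C)[Si](Cl)(C(C)C)C(C)C
Why: Standard phenol silylation with a silyl chloride and imidazole. Using the same silyl group as on ring A allows a single fluoride step at the end.

Step 6
Reactants: 14 3,5-bis(triisopropylsilyloxy)benzaldehyde
Product: 15 2,6-dibromo-3,5-bis(triisopropylsilyloxy)benzaldehyde
Conditions: NBS (2.2 equiv), MeCN, 0 °C to rt
Reagents that add atoms: N-bromosuccinimide, O=C1CCC(=O)N1Br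
Why: Electrophilic aromatic bromination: C-2 and C-6 are each ortho to one silyloxy group and para to the other, whereas C-4 lies between the two bulky silyl ethers. Dibromination should therefore stop at the 2,6-pattern, as it does for 3,5-dialkoxybenzaldehydes.

Step 7
Reactants: 15 2,6-dibromo-3,5-bis(triisopropylsilyloxy)benzaldehyde
Product: 16 2,6-bis(3-methylbut-2-en-1-yl)-3,5-bis(triisopropylsilyloxy)benzaldehyde
Conditions: tributyl(3-methylbut-2-en-1-yl)stannane (3 equiv), Pd(PPh3)4 (10 mol %), DMF, 100 °C
Reagents that add atoms: tributyl(3-methylbut-2-en-1-yl)stannane, CCCC[Sn](CCCC)(CCCC)CC=C(C)C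
Why: Twofold Stille coupling of aryl bromides activated by the ortho formyl group. Reductive elimination from the allylpalladium intermediate at its less substituted terminus should give the linear prenyl group, and the neutral conditions spare the aldehyde and the silyl ethers.

Step 8
Reactants: 16 2,6-bis(3-methylbut-2-en-1-yl)-3,5-bis(triisopropylsilyloxy)benzaldehyde
Product: 17 2-ethynyl-1,3-bis(3-methylbut-2-en-1-yl)-4,6-bis(triisopropylsilyloxy)benzene
Conditions: Me3SiCHN2, LiN(i-Pr)2, THF, −78 °C to rt
Reagents that add atoms: (trimethylsilyl)diazomethane, C[Si](C)(C)C=[N+]=[N-]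
Why: Colvin rearrangement: lithiated (trimethylsilyl)diazomethane adds to the non-enolisable aldehyde, Peterson elimination gives a diazoalkene, and loss of N2 gives an alkylidene carbene whose 1,2-hydrogen shift gives the terminal alkyne. The aprotic, low-temperature conditions spare the aryl silyl ethers, which carbonate in methanol would threaten.

Step 9
Reactants: 12 2-iodo-6-(2-methylbut-3-en-2-yl)-3,5-bis(triisopropylsilyloxy)phenol; 17 2-ethynyl-1,3-bis(3-methylbut-2-en-1-yl)-4,6-bis(triisopropylsilyloxy)benzene
Product: 19 2-[2,6-bis(3-methylbut-2-en-1-yl)-3,5-bis(triisopropylsilyloxy)phenyl]-7-(2-methylbut-3-en-2-yl)-4,6-bis(triisopropylsilyloxy)-1-benzofuran, via alkynylphenol 18 (not isolated)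
Conditions: PdCl2(PPh3)2 (5 mol %), CuI (10 mol %), Et3N, DMF, 60 then 90 °C, degassed
Reagents that add atoms: none
Why: Sonogashira coupling followed in the same flask by 5-endo-dig hydroalkoxylation, the standard benzofuran synthesis from an o-iodophenol and a terminal alkyne. C-3a–C-3 forms at the unhindered terminal alkyne carbon, and the phenol oxygen then adds to the metal-activated alkyne of 18 to form O-1–C-2; the silyl ethers and the three alkenes should be inert.

Step 10
Reactants: 19 2-[2,6-bis(3-methylbut-2-en-1-yl)-3,5-bis(triisopropylsilyloxy)phenyl]-7-(2-methylbut-3-en-2-yl)-4,6-bis(triisopropylsilyloxy)-1-benzofuran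
Product: 20 2-[3,5-dihydroxy-2,6-bis(3-methylbut-2-en-1-yl)phenyl]-7-(2-methylbut-3-en-2-yl)-1-benzofuran-4,6-diol (CNP0115465.0)
Conditions: n-Bu4NF, AcOH, THF, 0 °C to rt, argon
Reagents that add atoms: none
Why: Fluoride cleavage of aryl silyl ethers, which is fast because phenoxides are good leaving groups on silicon. Acetic acid buffers the phenoxides, so the prenyl and 1,1-dimethylallyl groups never meet acid and the tetraphenol never stands as a polyanion.

## Compound list

1 | ethyl 2,2-dimethylbut-3-enoate | CCOC(=O)C(C)(C)C=C | starting material
2 | lithium 1,1-dibromo-3,3-dimethylpenta-1,4-dien-2-olate | C=CC(C)(C)C(O[Li])=C(Br)Br | intermediate (not isolated)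
3 | lithium 3,3-dimethylpent-4-en-1-yn-1-olate | C=CC(C)(C)C#CO[Li] | intermediate (not isolated)
4 | [(3,3-dimethylpent-4-en-1-yn-1-yl)oxy]triisopropylsilane | C=CC(C)(C)C#CO[Si](C(C)C)(C(C)C)C(C)C | intermediate
5 | cyclobutane-1,3-dione | O=C1CC(=O)C1 | starting material
6 | 3-(triisopropylsilyloxy)cyclobut-2-en-1-one | O=C1C=C(O[Si](C(C)C)(C(C)C)C(C)C)C1 | intermediate
7 | 3-(triisopropylsilyloxy)buta-1,3-dien-1-one | O=C=CC(=C)O[Si](C(C)C)(C(C)C)C(C)C | intermediate (not isolated)
8 | 2-(2-methylbut-3-en-2-yl)-3-(triisopropylsilyloxy)-4-[1-(triisopropylsilyloxy)ethenyl]cyclobut-2-en-1-one, racemic | O=C1C(C(C)(C)C=C)=C(O[Si](C(C)C)(C(C)C)C(C)C)C1C(=C)O[Si](C(C)C)(C(C)C)C(C)C | intermediate (not isolated)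
9 | (3E)-2-(2-methylbut-3-en-2-yl)-3,5-bis(triisopropylsilyloxy)hexa-1,3,5-trien-1-one | O=C=C(C(C)(C)C=C)/C(O[Si](C(C)C)(C(C)C)C(C)C)=C\C(=C)O[Si](C(C)C)(C(C)C)C(C)C | intermediate (not isolated)
10 | 2-(2-methylbut-3-en-2-yl)-3,5-bis(triisopropylsilyloxy)cyclohexa-2,4-dien-1-one | O=C1CC(O[Si](C(C)C)(C(C)C)C(C)C)=CC(O[Si](C(C)C)(C(C)C)C(C)C)=C1C(C)(C)C=C | intermediate (not isolated)
11 | 2-(2-methylbut-3-en-2-yl)-3,5-bis(triisopropylsilyloxy)phenol | Oc1cc(O[Si](C(C)C)(C(C)C)C(C)C)cc(O[Si](C(C)C)(C(C)C)C(C)C)c1C(C)(C)C=C | intermediate
12 | 2-iodo-6-(2-methylbut-3-en-2-yl)-3,5-bis(triisopropylsilyloxy)phenol | Oc1c(I)c(O[Si](C(C)C)(C(C)C)C(C)C)cc(O[Si](C(C)C)(C(C)C)C(C)C)c1C(C)(C)C=C | intermediate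
13 | 3,5-dihydroxybenzaldehyde | O=Cc1cc(O)cc(O)c1 | starting material
14 | 3,5-bis(triisopropylsilyloxy)benzaldehyde | O=Cc1cc(O[Si](C(C)C)(C(C)C)C(C)C)cc(O[Si](C(C)C)(C(C)C)C(C)C)c1 | intermediate
15 | 2,6-dibromo-3,5-bis(triisopropylsilyloxy)benzaldehyde | O=Cc1c(Br)c(O[Si](C(C)C)(C(C)C)C(C)C)cc(O[Si](C(C)C)(C(C)C)C(C)C)c1Br | intermediate
16 | 2,6-bis(3-methylbut-2-en-1-yl)-3,5-bis(triisopropylsilyloxy)benzaldehyde | O=Cc1c(CC=C(C)C)c(O[Si](C(C)C)(C(C)C)C(C)C)cc(O[Si](C(C)C)(C(C)C)C(C)C)c1CC=C(C)C | intermediate
17 | 2-ethynyl-1,3-bis(3-methylbut-2-en-1-yl)-4,6-bis(triisopropylsilyloxy)benzene | C#Cc1c(CC=C(C)C)c(O[Si](C(C)C)(C(C)C)C(C)C)cc(O[Si](C(C)C)(C(C)C)C(C)C)c1CC=C(C)C | intermediate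
18 | 2-{[2,6-bis(3-methylbut-2-en-1-yl)-3,5-bis(triisopropylsilyloxy)phenyl]ethynyl}-6-(2-methylbut-3-en-2-yl)-3,5-bis(triisopropylsilyloxy)phenol | Oc1c(C#Cc2c(CC=C(C)C)c(O[Si](C(C)C)(C(C)C)C(C)C)cc(O[Si](C(C)C)(C(C)C)C(C)C)c2CC=C(C)C)c(O[Si](C(C)C)(C(C)C)C(C)C)cc(O[Si](C(C)C)(C(C)C)C(C)C)c1C(C)(C)C=C | intermediate (not isolated)
19 | 2-[2,6-bis(3-methylbut-2-en-1-yl)-3,5-bis(triisopropylsilyloxy)phenyl]-7-(2-methylbut-3-en-2-yl)-4,6-bis(triisopropylsilyloxy)-1-benzofuran | C=CC(C)(C)c1c(O[Si](C(C)C)(C(C)C)C(C)C)cc(O[Si](C(C)C)(C(C)C)C(C)C)c2cc(-c3c(CC=C(C)C)c(O[Si](C(C)C)(C(C)C)C(C)C)cc(O[Si](C(C)C)(C(C)C)C(C)C)c3CC=C(C)C)oc12 | intermediate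
20 | 2-[3,5-dihydroxy-2,6-bis(3-methylbut-2-en-1-yl)phenyl]-7-(2-methylbut-3-en-2-yl)-1-benzofuran-4,6-diol (CNP0115465.0) | C=CC(C)(C)c1c(O)cc(O)c2cc(-c3c(CC=C(C)C)c(O)cc(O)c3CC=C(C)C)oc12 | target

## Step count and risk

Total step count: 10.

Longest linear sequence: 6 steps (13 → 14 → 15 → 16 → 17 → 19 → 20). The ring A branch is 5 steps from 1, with step 2 in parallel.

**Step 3 (key step).** The most likely failure is a thermal mismatch. The 3-silyloxy donor stabilises cyclobutenone 6, so its 4π opening may need temperatures at which the siloxyalkyne isomerises to a silylketene by migration of silicon from oxygen to carbon. Meanwhile the [2+2] at the alkyne carbon bearing the quaternary centre is slow enough for the vinylketene to dimerise or to acylate the product phenol. The fallback sets out from 4 and returns at 11; it generates the same vinylketene photochemically at room temperature. Butane-2,3-dione is converted with i-Pr3SiOTf and Et3N into 3-(triisopropylsilyloxy)but-3-en-2-one F1. Detrifluoroacetylative diazo transfer (LiN(SiMe3)2 and CF3CO2CH2CF3, then MsN3 and Et3N) gives 1-diazo-3-(triisopropylsilyloxy)but-3-en-2-one F2. Irradiation of F2 with 4 triggers a photochemical Wolff rearrangement to vinylketene 7 at room temperature, where 4 is stable, and gentle heating afterwards completes the 4π/6π sequence to 11.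

**Step 4.** The iodonium source may engage the 1,1-dimethylallyl alkene with the neighbouring hydroxyl (iodoetherification), or a second iodination may follow at the position between the two silyl ethers. The fallback sets out from 11 and returns at 12; it replaces electrophilic substitution by directed metalation. The phenol is protected with NaH and MeOCH2Cl as 1-(methoxymethoxy)-2-(2-methylbut-3-en-2-yl)-3,5-bis(triisopropylsilyloxy)benzene F3. Lithiation ortho to the acetal oxygen with s-BuLi and TMEDA at −78 °C, then quenching with I2, gives 2-iodo-1-(methoxymethoxy)-6-(2-methylbut-3-en-2-yl)-3,5-bis(triisopropylsilyloxy)benzene F4. ZnBr2 with n-PrSH in CH2Cl2 removes the acetal without touching the silyl ethers or the alkene.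

**Step 9.** Oxidative addition into the electron-rich, doubly ortho-substituted iodophenol may be slow enough for oxidative dimerisation of 17 to take over. The ring closure may also stall at 18, because the alkyne carbon under attack carries the 2,6-diprenylaryl group. The fallback sets out from 12 and returns at 19; it separates the two events. Acetylation (Ac2O, Et3N, DMAP) gives 2-iodo-6-(2-methylbut-3-en-2-yl)-3,5-bis(triisopropylsilyloxy)phenyl acetate F5, a better partner for zerovalent palladium. Sonogashira coupling with 17 near room temperature gives 2-{[2,6-bis(3-methylbut-2-en-1-yl)-3,5-bis(triisopropylsilyloxy)phenyl]ethynyl}-6-(2-methylbut-3-en-2-yl)-3,5-bis(triisopropylsilyloxy)phenyl acetate F6. Hydrazine hydrate in THF–MeOH removes the acetate to give 18, which is isolated and closed to 19 with a cationic monovalent gold catalyst (AuCl(PPh3) with AgOTf, toluene, rt).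

**Step 7.** The second coupling, at a bromide flanked by formyl and silyloxy groups, may be incomplete. Allyl transposition at palladium may deliver some 1,1-dimethylallyl groups, and protodebromination may compete. The fallback sets out from 15 and returns at 16; it builds each prenyl group in two stages. Stille coupling with allyltributylstannane and Pd(PPh3)4, which has no regiochemical issue and is less hindered, gives 2,6-diallyl-3,5-bis(triisopropylsilyloxy)benzaldehyde F7. Double cross-metathesis with 2-methylbut-2-ene and the second-generation Grubbs catalyst converts both allyl groups into prenyl groups.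

**Step 1.** Addition of LiCHBr2 to an ester carbonyl next to a quaternary carbon may be incomplete at −78 °C, and silylation of the ynolate on carbon may compete with silylation on oxygen. The fallback sets out from 1 and returns at 4; it reaches ynolate 3 by oxidation of an acetylide. Reduction with i-Bu2AlH at −78 °C gives 2,2-dimethylbut-3-enal F8. The Ohira–Bestmann reagent with K2CO3 in methanol gives 3,3-dimethylpent-4-en-1-yne F9, handled in solution because of its volatility. Deprotonation with LiN(SiMe3)2 and oxidation of the lithium acetylide with t-BuOOLi gives ynolate 3, which is silylated with i-Pr3SiOTf as in step 1.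

## Further compounds

F1 | step 3 | 3-(triisopropylsilyloxy)but-3-en-2-one | CC(=O)C(=C)O[Si](C(C)C)(C(C)C)C(C)C
F2 | step 3 | 1-diazo-3-(triisopropylsilyloxy)but-3-en-2-one | [N-]=[N+]=CC(=O)C(=C)O[Si](C(C)C)(C(C)C)C(C)C
F3 | step 4 | 1-(methoxymethoxy)-2-(2-methylbut-3-en-2-yl)-3,5-bis(triisopropylsilyloxy)benzene | COCOc1cc(O[Si](C(C)C)(C(C)C)C(C)C)cc(O[Si](C(C)C)(C(C)C)C(C)C)c1C(C)(C)C=C
F4 | step 4 | 2-iodo-1-(methoxymethoxy)-6-(2-methylbut-3-en-2-yl)-3,5-bis(triisopropylsilyloxy)benzene | COCOc1c(I)c(O[Si](C(C)C)(C(C)C)C(C)C)cc(O[Si](C(C)C)(C(C)C)C(C)C)c1C(C)(C)C=C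
F5 | step 9 | 2-iodo-6-(2-methylbut-3-en-2-yl)-3,5-bis(triisopropylsilyloxy)phenyl acetate | CC(=O)Oc1c(I)c(O[Si](C(C)C)(C(C)C)C(C)C)cc(O[Si](C(C)C)(C(C)C)C(C)C)c1C(C)(C)C=C
F6 | step 9 | 2-{[2,6-bis(3-methylbut-2-en-1-yl)-3,5-bis(triisopropylsilyloxy)phenyl]ethynyl}-6-(2-methylbut-3-en-2-yl)-3,5-bis(triisopropylsilyloxy)phenyl acetate | CC(=O)Oc1c(C#Cc2c(CC=C(C)C)c(O[Si](C(C)C)(C(C)C)C(C)C)cc(O[Si](C(C)C)(C(C)C)C(C)C)c2CC=C(C)C)c(O[Si](C(C)C)(C(C)C)C(C)C)cc(O[Si](C(C)C)(C(C)C)C(C)C)c1C(C)(C)C=C
F7 | step 7 | 2,6-diallyl-3,5-bis(triisopropylsilyloxy)benzaldehyde | O=Cc1c(CC=C)c(O[Si](C(C)C)(C(C)C)C(C)C)cc(O[Si](C(C)C)(C(C)C)C(C)C)c1CC=C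
F8 | step 1 | 2,2-dimethylbut-3-enal | C=CC(C)(C)C=O
F9 | step 1 | 3,3-dimethylpent-4-en-1-yne | C=CC(C)(C)C#C
A1 | alternative 1 | 2-[3,5-bis(methoxymethoxy)-2,6-bis(3-methylbut-2-en-1-yl)phenyl]-4,6-bis(methoxymethoxy)-7-(2-methylbut-3-en-2-yl)-1-benzofuran | C=CC(C)(C)c1c(OCOC)cc(OCOC)c2cc(-c3c(CC=C(C)C)c(OCOC)cc(OCOC)c3CC=C(C)C)oc12
A2 | alternative 1 | {2-[3,5-bis(methoxymethoxy)-2,6-bis(3-methylbut-2-en-1-yl)benzoyloxy]-4,6-bis(methoxymethoxy)-3-(2-methylbut-3-en-2-yl)benzyl}triphenylphosphonium bromide | C=CC(C)(C)c1c(OCOC)cc(OCOC)c(C[P+](c2ccccc2)(c2ccccc2)c2ccccc2)c1OC(=O)c1c(CC=C(C)C)c(OCOC)cc(OCOC)c1CC=C(C)C.[Br-]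
A3 | alternative 2 | 5-[4,6-bis(methoxymethoxy)-7-(2-methylbut-3-en-2-yl)-1-benzofuran-2-yl]-4,6-bis(3-methylbut-2-en-1-yl)cyclohexane-1,3-dione (diastereomer mixture) | O=C1CC(=O)C(CC=C(C)C)C(c2cc3c(OCOC)cc(OCOC)c(C(C)(C)C=C)c3o2)C1CC=C(C)C
A4 | alternative 2 | methyl 3-[4,6-bis(methoxymethoxy)-7-(2-methylbut-3-en-2-yl)-1-benzofuran-2-yl]-2,4-bis(3-methylbut-2-en-1-yl)-5-oxohexanoate (diastereomer mixture) | COC(=O)C(CC=C(C)C)C(c1cc2c(OCOC)cc(OCOC)c(C(C)(C)C=C)c2o1)C(CC=C(C)C)C(C)=O
A5 | alternative 3 | 2-[3,5-bis(methoxymethoxy)-2,6-bis(3-methylbut-2-en-1-yl)phenyl]-7-(2-methylbut-3-en-2-yl)-1-benzofuran-4,6-diol | C=CC(C)(C)c1c(O)cc(O)c2cc(-c3c(CC=C(C)C)c(OCOC)cc(OCOC)c3CC=C(C)C)oc12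
A6 | alternative 3 | methyl 5-[3,5-bis(methoxymethoxy)-2,6-bis(3-methylbut-2-en-1-yl)phenyl]-2-(4,4-dimethyl-2-oxohex-5-en-3-yl)furan-3-carboxylate (racemic) | COC(=O)c1cc(-c2c(CC=C(C)C)c(OCOC)cc(OCOC)c2CC=C(C)C)oc1C(C(C)=O)C(C)(C)C=C
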